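**Plan**

- Labels: ring A (methylated catechol) has the CH2 bridge on C1, oxygens on C2 and C3, the cyclopentyl group on C4 and methyl on C6. Ring B has the bridge on C1′, oxygens on C3′ and C4′ and the cyclopentyl group on C5′. C1″ is the quaternary cyclopentyl carbon.
- Enabling feature: in both arenes C1″ sits on a ring carbon (C4, C5′) directly ortho to a phenolic oxygen (O–C3, O–C4′), so each aryl–C1″ bond can be delivered from that oxygen.
- Cuts, in retrosynthetic order: the two O–CH3 bonds and the two ring C=C bonds (reduction); both aryl–C1″ bonds together, back to aryl cyclopentenyl ethers; the two ArO–C bonds; the bridge-carbon–C1′ bond; the C6–CH3 bond.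
- Forward: the ring A aldehyde and the ring B aryllithium give the diarylmethane. No ring is built; the cyclopentene comes intact from 4,4-dimethylcyclopentenone, is attached to both phenol oxygens and is then moved from O to C on both rings in one operation. Hydrogenation and demethylation finish the route.
- Stereochemistry: one CBS reduction sets an (R)-carbinol, Mitsunobu inversion gives two (S) C–O centres, and suprafacial [3,3] transfer turns them into the two (S) quaternary carbons. Nothing later touches them.

Key step: step 12

Assumption: in the CBS reduction of 3,4,4-trimethylcyclopent-2-en-1-one the alkenyl flank is taken to act as the larger carbonyl substituent, as for other cyclic enones, so the (S)-catalyst should give the (R)-carbinol; were the sense opposite, the (R)-catalyst would be used with no other change.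

**Route**

Step 1
Reactants: 1 2,3-dihydroxybenzaldehyde
Product: 2 3-(benzyloxy)-2-hydroxybenzaldehyde
Conditions: NaH (2.2 equiv), DMSO, rt; BnBr (1.0 equiv); aq. HCl
Reagents that add atoms: benzyl bromide, BrCc1ccccc1
Why: Williamson etherification of the dianion, in which the 2-oxygen is held by chelation to the neighbouring formyl group, so the free 3-phenoxide should be the one benzylated.

Step 2
Reactants: 2 3-(benzyloxy)-2-hydroxybenzaldehyde
Product: 3 3-(benzyloxy)-2-methoxybenzaldehyde
Conditions: MeI, K2CO3, DMF, rt
Reagents that add atoms: iodomethane, CI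
Why: Williamson O-methylation of the only remaining acidic site, the formyl-chelated phenol.

Step 3
Reactants: 3 3-(benzyloxy)-2-methoxybenzaldehyde
Product: 4 3-(benzyloxy)-6-bromo-2-methoxybenzaldehyde
Conditions: NBS, DMF, rt, dark
Reagents that add atoms: N-bromosuccinimide, O=C1CCC(=O)N1Br
Why: Electrophilic aromatic bromination in which the 2-methoxy group, twisted out of conjugation by its two neighbours, directs weakly, so the 3-benzyloxy group should send bromine to its para position C6, the known pattern for 2,3-dialkoxybenzaldehydes.

Step 4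
Reactants: 4 3-(benzyloxy)-6-bromo-2-methoxybenzaldehyde
Product: 5 3-(benzyloxy)-2-methoxy-6-methylbenzaldehyde
Conditions: (MeBO)3, Pd(dppf)Cl2 (5 mol %), K2CO3, dioxane/H2O, 100 °C
Reagents that add atoms: trimethylboroxine, CB1OB(C)OB(C)O1
Why: Suzuki–Miyaura methylation of an aryl bromide activated toward oxidative addition by the ortho-formyl group; the benzyl and methyl ethers are inert.

Step 5
Reactants: 6 4-bromo-2-methoxyphenol
Product: 7 1-(benzyloxy)-4-bromo-2-methoxybenzene
Conditions: BnBr, K2CO3, DMF, rt
Reagents that add atoms: benzyl bromide, BrCc1ccccc1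
Why: Williamson etherification of a simple guaiacol-type phenol.

Step 6
Reactants: 7 1-(benzyloxy)-4-bromo-2-methoxybenzene; 5 3-(benzyloxy)-2-methoxy-6-methylbenzaldehyde
Product: 9 [3-(benzyloxy)-2-methoxy-6-methylphenyl][4-(benzyloxy)-3-methoxyphenyl]methanol (racemic), via aryllithium 8 (not isolated)
Conditions: n-BuLi, THF, −78 °C; then 5, −78 → 0 °C; H2O
Reagents that add atoms: none
Why: Bromine–lithium exchange outruns deprotonation of the benzyl ether at −78 °C and the aryllithium then undergoes 1,2-addition to the aldehyde; the carbinol centre is formed racemic and is removed in step 7.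

Step 7
Reactants: 9 [3-(benzyloxy)-2-methoxy-6-methylphenyl][4-(benzyloxy)-3-methoxyphenyl]methanol
Product: 10 3-[(4-hydroxy-3-methoxyphenyl)methyl]-2-methoxy-4-methylphenol
Conditions: H2 (3 atm), 10% Pd/C, EtOAc–AcOH, rt
Reagents that add atoms: none
Why: Catalytic hydrogenolysis should cleave both O-benzyl ethers and the doubly benzylic, electron-rich C–OH bond under mild acid, leaving the methyl ethers and arenes untouched.

Step 8
Reactants: 11 4,4-dimethylcyclopent-2-en-1-one
Product: 12 trimethyl[(3,4,4-trimethylcyclopent-1-en-1-yl)oxy]silane (racemic)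
Conditions: MeMgBr, CuBr·SMe2 (10 mol %), TMSCl, THF, −78 → −30 °C; Et3N
Reagents that add atoms: methylmagnesium bromide, C[Mg]Br; chlorotrimethylsilane, C[Si](C)(C)Cl
Why: Copper-catalysed conjugate addition accelerated by TMSCl, which traps the enolate regiospecifically as the silyl enol ether; the new methine centre is racemic and is erased in step 9.

Step 9
Reactants: 12 trimethyl[(3,4,4-trimethylcyclopent-1-en-1-yl)oxy]silane
Product: 13 3,4,4-trimethylcyclopent-2-en-1-one
Conditions: Pd(OAc)2 (1.05 equiv), MeCN, rt
Reagents that add atoms: none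
Why: Saegusa–Ito oxidation, in which the palladium enolate has a β-hydrogen only at the methyl-bearing C3, so the double bond must return in conjugation carrying the new methyl group.

Step 10
Reactants: 13 3,4,4-trimethylcyclopent-2-en-1-one
Product: 14 (1R)-3,4,4-trimethylcyclopent-2-en-1-ol
Conditions: (S)-2-methyl-CBS-oxazaborolidine (15 mol %), catecholborane, toluene, −78 °C; MeOH, then aq. NaOH
Reagents that add atoms: none
Why: Corey–Bakshi–Shibata reduction, in which the ketone binds the catalyst boron with the alkenyl flank away from the ring substituents and hydride is delivered to one carbonyl face only, so the carbinol centre is set (R) by catalyst control and 1,2-reduction is exclusive.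

Step 11
Reactants: 10 3-[(4-hydroxy-3-methoxyphenyl)methyl]-2-methoxy-4-methylphenol; 14 (1R)-3,4,4-trimethylcyclopent-2-en-1-ol (2.5 equiv)
Product: 15 2-methoxy-3-({3-methoxy-4-{[(1S)-3,4,4-trimethylcyclopent-2-en-1-yl]oxy}phenyl}methyl)-4-methyl-1-{[(1S)-3,4,4-trimethylcyclopent-2-en-1-yl]oxy}benzene
Conditions: PPh3, DIAD, toluene, 0 °C → rt
Reagents that add atoms: none
Why: Double Mitsunobu etherification, each phenol displacing the oxyphosphonium group by SN2 with inversion so that the (R)-carbinol becomes the (S)-aryl ether; SN2′ attack would have to occur at the fully substituted C3 next to the gem-dimethyl carbon and is disfavoured.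

Step 12
Reactants: 15 the (S,S)-bis(cyclopentenyl) ether
Product: 16 3-({4-hydroxy-3-methoxy-5-[(1S)-1,5,5-trimethylcyclopent-2-en-1-yl]phenyl}methyl)-2-methoxy-4-methyl-6-[(1S)-1,5,5-trimethylcyclopent-2-en-1-yl]phenol
Conditions: PhNEt2 (degassed), 180 °C, sealed tube, Ar
Reagents that add atoms: none
Why: Each arm should undergo a concerted aromatic Claisen ([3,3]-sigmatropic) rearrangement through a six-membered transition state in which the O–C1 bond breaks while C3 of the cyclopentenyl unit bonds to the only free ortho carbon (C4 of ring A, C5′ of ring B), after which a proton shift restores the phenol. The closest known reactions are the thermal aromatic Claisen rearrangement of cycloalk-2-enyl aryl ethers with 1,3-chirality transfer and that of γ,γ-disubstituted allyl aryl ethers to ortho-tert-alkyl phenols; here the same event runs twice and next to a gem-dimethyl carbon. No ring is closed; two aryl–C bonds and two quaternary centres are formed. Both new stereocentres are controlled by the (S) C–O carbons, because the five-membered ring enforces a suprafacial shift and carbon arrives on the face that carried oxygen, giving (S) at both. The step needs ortho-regioselectivity and stereochemical fidelity: in each arene the second ortho position carries OMe and the para position is substituted, so migration to those sites can only revert, and the basic, weakly polar amine medium is chosen to keep the ethers from ionising to an allyl cation that would scramble configuration or eliminate.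

Step 13
Reactants: 16 the bis(cyclopentenyl) bis-phenol
Product: 17 3-({4-hydroxy-3-methoxy-5-[(1S)-1,2,2-trimethylcyclopentyl]phenyl}methyl)-2-methoxy-4-methyl-6-[(1S)-1,2,2-trimethylcyclopentyl]phenol
Conditions: H2 (1 atm), 10% Pd/C, EtOAc, rt
Reagents that add atoms: none
Why: Heterogeneous catalytic hydrogenation of two cis-disubstituted cyclopentene double bonds; the quaternary centres are not involved and keep their configuration.

Step 14
Reactants: 17 the saturated bis-phenol dimethyl ether
Product: 18 3-({3,4-dihydroxy-5-[(1S)-1,2,2-trimethylcyclopentyl]phenyl}methyl)-4-methyl-6-[(1S)-1,2,2-trimethylcyclopentyl]benzene-1,2-diol (CNP0137546.1)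
Conditions: BBr3, CH2Cl2, −78 → 0 °C; H2O
Reagents that add atoms: none
Why: Lewis-acid aryl methyl ether cleavage, BBr3 coordinating each methoxy oxygen and bromide removing the methyl group by SN2; no alkene remains and the quaternary centres cannot epimerise.

**Compound list**

1 | 2,3-dihydroxybenzaldehyde | O=Cc1cccc(O)c1O | starting material
2 | 3-(benzyloxy)-2-hydroxybenzaldehyde | O=Cc1cccc(OCc2ccccc2)c1O | intermediate
3 | 3-(benzyloxy)-2-methoxybenzaldehyde | COc1c(C=O)cccc1OCc1ccccc1 | intermediate
4 | 3-(benzyloxy)-6-bromo-2-methoxybenzaldehyde | COc1c(C=O)c(Br)ccc1OCc1ccccc1 | intermediate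
5 | 3-(benzyloxy)-2-methoxy-6-methylbenzaldehyde | COc1c(C=O)c(C)ccc1OCc1ccccc1 | intermediate
6 | 4-bromo-2-methoxyphenol | COc1cc(Br)ccc1O | starting material
7 | 1-(benzyloxy)-4-bromo-2-methoxybenzene | COc1cc(Br)ccc1OCc1ccccc1 | intermediate
8 | [4-(benzyloxy)-3-methoxyphenyl]lithium | [Li]c1ccc(OCc2ccccc2)c(OC)c1 | intermediate
9 | [3-(benzyloxy)-2-methoxy-6-methylphenyl][4-(benzyloxy)-3-methoxyphenyl]methanol (racemic) | COc1c(C(O)c2ccc(OCc3ccccc3)c(OC)c2)c(C)ccc1OCc1ccccc1 | intermediate
10 | 3-[(4-hydroxy-3-methoxyphenyl)methyl]-2-methoxy-4-methylphenol | Cc1ccc(O)c(OC)c1Cc1ccc(O)c(OC)c1 | intermediate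
11 | 4,4-dimethylcyclopent-2-en-1-one | CC1(C)CC(=O)C=C1 | starting material
12 | trimethyl[(3,4,4-trimethylcyclopent-1-en-1-yl)oxy]silane (racemic) | CC1C=C(O[Si](C)(C)C)CC1(C)C | intermediate
13 | 3,4,4-trimethylcyclopent-2-en-1-one | CC1=CC(=O)CC1(C)C | intermediate
14 | (1R)-3,4,4-trimethylcyclopent-2-en-1-ol | O[C@H]1C=C(C)C(C)(C)C1 | intermediate
15 | 2-methoxy-3-({3-methoxy-4-{[(1S)-3,4,4-trimethylcyclopent-2-en-1-yl]oxy}phenyl}methyl)-4-methyl-1-{[(1S)-3,4,4-trimethylcyclopent-2-en-1-yl]oxy}benzene | Cc1ccc(O[C@@H]2C=C(C)C(C)(C)C2)c(OC)c1Cc1cc(OC)c(O[C@@H]2C=C(C)C(C)(C)C2)cc1 | intermediate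
16 | 3-({4-hydroxy-3-methoxy-5-[(1S)-1,5,5-trimethylcyclopent-2-en-1-yl]phenyl}methyl)-2-methoxy-4-methyl-6-[(1S)-1,5,5-trimethylcyclopent-2-en-1-yl]phenol | Cc1cc([C@@]2(C)C=CCC2(C)C)c(O)c(OC)c1Cc1cc(OC)c(O)c([C@@]2(C)C=CCC2(C)C)c1 | intermediate
17 | 3-({4-hydroxy-3-methoxy-5-[(1S)-1,2,2-trimethylcyclopentyl]phenyl}methyl)-2-methoxy-4-methyl-6-[(1S)-1,2,2-trimethylcyclopentyl]phenol | Cc1cc([C@@]2(C)CCCC2(C)C)c(O)c(OC)c1Cc1cc(OC)c(O)c([C@@]2(C)CCCC2(C)C)c1 | intermediate
18 | 3-({3,4-dihydroxy-5-[(1S)-1,2,2-trimethylcyclopentyl]phenyl}methyl)-4-methyl-6-[(1S)-1,2,2-trimethylcyclopentyl]benzene-1,2-diol | Cc1cc([C@@]2(C)CCCC2(C)C)c(O)c(O)c1Cc1cc(O)c(O)c([C@@]2(C)CCCC2(C)C)c1 | target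

**Totals**

Total step count: 14.
Longest linear sequence: 10 steps (steps 1–4, 6, 7, 11–14).

**Steps most likely to fail**

Step 12. At the temperature needed to form a bond at the crowded C3 terminus, the allylic C–O bonds may instead break heterolytically or by elimination. The cyclopentenyl groups would then be lost as diene or return with scrambled position and configuration, and with two arms any such leakage counts twice.

The fallback sets out from 10 and 14 and comes back to the route at 17. It makes the same two aryl–C bonds by copper-mediated anti-SN2′ allylic substitution instead of a sigmatropic shift.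
- Phenol-directed bromination of 10 (NBS, 2 equiv) should give ortho,ortho′-dibromo bis-phenol F1, since in each ring the para position is occupied.
- Benzylation (BnBr, K2CO3) gives dibromo bis(benzyl ether) F2.
- Alcohol 14 is esterified with picolinic acid (Steglich conditions) to (1R)-3,4,4-trimethylcyclopent-2-en-1-yl picolinate F3.
- Double bromine–lithium exchange of F2 (t-BuLi, −78 °C), transmetalation with MgBr2 and reaction with F3 in the presence of CuBr·SMe2 is expected to deliver each aryl group to C3 anti to the chelating leaving group. This is a known way to benzylic quaternary carbons with 1,3-chirality transfer.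
- Because 14 is used without inversion and the substitution is anti, the same (S) centres should result in bis(cyclopentenyl) bis(benzyl ether) F4.
- Hydrogenation over Pd/C then saturates both double bonds and removes both benzyl groups, giving 17.

Step 11. The activated allylic oxyphosphonium intermediate may ionise before the phenol attacks, with erosion of configuration, elimination to the diene, or an incomplete second etherification.

The fallback sets out from 13 and 10 and comes back at 15.
- Reduction of 13 under the conditions of step 10 but with the (R)-catalyst should give (1S)-3,4,4-trimethylcyclopent-2-en-1-ol F5.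
- Methyl chloroformate and pyridine convert it into methyl (1S)-3,4,4-trimethylcyclopent-2-en-1-yl carbonate F6.
- Tsuji–Trost allylic etherification of 10 with F6 (Pd2(dba)3, dppf, THF, rt) proceeds by ionisation anti to palladium and phenoxide attack anti to palladium at the unhindered C1 terminus. The net result is retention, so the (S,S)-bis-ether 15 should form without an SN2 step.

Step 10. Facial discrimination may be poor because the CH2–CMe2 flank and the alkenyl flank of 13 are of similar size. A modest shortfall is buffered, since the minor enantiomer of 14 ends up mostly in diastereomers of 15 that differ from the (S,S) compound.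

The fallback sets out from 13 and comes back at 14.
- Bromination–dehydrobromination (Br2, then Et3N, CH2Cl2) should give 2-bromo-3,4,4-trimethylcyclopent-2-en-1-one F7, whose bromoalkene flank is unambiguously the larger one.
- CBS reduction with the same (S)-catalyst should give (1R)-2-bromo-3,4,4-trimethylcyclopent-2-en-1-ol F8.
- Bromine–lithium exchange (t-BuLi, THF, −78 °C) and protonation remove the halogen and return 14.

**Further compounds**

F1 | step 12 | 6-bromo-3-[(3-bromo-4-hydroxy-5-methoxyphenyl)methyl]-2-methoxy-4-methylphenol | Cc1cc(Br)c(O)c(OC)c1Cc1cc(OC)c(O)c(Br)c1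
F2 | step 12 | 2-(benzyloxy)-4-{[4-(benzyloxy)-3-bromo-5-methoxyphenyl]methyl}-1-bromo-3-methoxy-5-methylbenzene | Cc1cc(Br)c(OCc2ccccc2)c(OC)c1Cc1cc(OC)c(OCc2ccccc2)c(Br)c1
F3 | step 12 | (1R)-3,4,4-trimethylcyclopent-2-en-1-yl pyridine-2-carboxylate | O=C(O[C@H]1C=C(C)C(C)(C)C1)c1ccccn1
F4 | step 12 | 2-(benzyloxy)-4-({4-(benzyloxy)-3-methoxy-5-[(1S)-1,5,5-trimethylcyclopent-2-en-1-yl]phenyl}methyl)-3-methoxy-5-methyl-1-[(1S)-1,5,5-trimethylcyclopent-2-en-1-yl]benzene | Cc1cc([C@@]2(C)C=CCC2(C)C)c(OCc2ccccc2)c(OC)c1Cc1cc(OC)c(OCc2ccccc2)c([C@@]2(C)C=CCC2(C)C)c1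
F5 | step 11 | (1S)-3,4,4-trimethylcyclopent-2-en-1-ol | O[C@@H]1C=C(C)C(C)(C)C1
F6 | step 11 | methyl (1S)-3,4,4-trimethylcyclopent-2-en-1-yl carbonate | COC(=O)O[C@@H]1C=C(C)C(C)(C)C1
F7 | step 10 | 2-bromo-3,4,4-trimethylcyclopent-2-en-1-one | CC1=C(Br)C(=O)CC1(C)C
F8 | step 10 | (1R)-2-bromo-3,4,4-trimethylcyclopent-2-en-1-ol | O[C@H]1C(Br)=C(C)C(C)(C)C1
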